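**Assumption:** the carbinol carbon encoded in the SMILES is (R), and the route targets that enantiomer.

## Retrosynthetic overview

1. Gravicycle ⇐ hydrogenolysis of its tri‑O‑benzyl ether ⇐ ring‑closing metathesis (C2–C3 of the C14 bridge) and hydrogenation; the 22‑membered ring is formed last.
2. The RCM diene ⇐ a terminal acetonide excised to a vinyl group (hydrolysis, then diol → alkene), so the bought stereocentre ends up as the CH2 next to the carbinol.
3. Ring A and the hindered diaryl ether ⇐ Danheiser benzannulation (4π opening / [2+2] / 4π opening / 6π closure) of a ring‑B aryl ethynyl ether with 3‑(tridec‑12‑enyl)cyclobutenone.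
4. The (R)‑benzylic carbinol ⇐ Felkin–Anh hydride reduction of an aryl ketone made from ArLi and the Weinreb amide of (S)‑glyceric acid acetonide.
5. Ring order: ring B (bought as resorcinol dibenzyl ether) → ring A (benzannulation) → macrocycle (RCM).

## Route

**Step 1**
Reactants: **1**, 1,3‑bis(benzyloxy)benzene
Product: **2**, 2,6‑bis(benzyloxy)phenol
Conditions: n‑BuLi, THF, 0 °C→rt; B(OMe)3, –78 °C→rt; then H2O2, aq NaOH, 0 °C
Reagents that add atoms: hydrogen peroxide, OO
Why: Directed ortho‑metalation at the doubly activated C2, borylation and oxidative C–B→C–O migration give the phenol.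

**Step 2**
Reactants: **2**
Product: **3**, 4‑bromo‑2,6‑bis(benzyloxy)phenol
Conditions: NBS, cat. NaH, CHCl3, –45 °C→rt
Reagents that add atoms: N‑bromosuccinimide, O=C1CCC(=O)N1Br
Why: Electrophilic aromatic bromination para to the free OH, with both ortho positions blocked.

**Step 3**
Reactants: **3**
Product: **4**, [4‑bromo‑2,6‑bis(benzyloxy)phenoxy](tert‑butyl)dimethylsilane
Conditions: TBSCl, imidazole, DMF, rt
Reagents that add atoms: TBSCl, CC(C)(C)[Si](C)(C)Cl
Why: Silylation masks the acidic phenol for the organolithium step and keeps the para oxygen from deactivating the later ketone.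

**Step 4**
Reactants: **5**, methyl (S)‑2,2‑dimethyl‑1,3‑dioxolane‑4‑carboxylate
Product: **6**, (S)‑N‑methoxy‑N,2,2‑trimethyl‑1,3‑dioxolane‑4‑carboxamide
Conditions: MeNH(OMe)·HCl, i‑PrMgCl, THF, –20 °C
Reagents that add atoms: N,O‑dimethylhydroxylamine hydrochloride, CNOC.Cl
Why: Aminolysis by the chloromagnesium amide gives the Weinreb amide without touching the α‑alkoxy stereocentre.

**Step 5**
Reactants: **4** and **6**
Product: **7**, [3,5‑bis(benzyloxy)‑4‑(TBS‑oxy)phenyl][(4S)‑2,2‑dimethyl‑1,3‑dioxolan‑4‑yl]methanone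
Conditions: t‑BuLi (2 equiv), THF, –78 °C; then **6**, –78→0 °C; aq NH4Cl
Reagents that add atoms: none
Why: Br–Li exchange and Weinreb ketone synthesis; the stable chelated tetrahedral intermediate prevents over‑addition and α‑epimerisation.

**Step 6**
Reactants: **7**
Product: **8**, (S)‑[3,5‑bis(benzyloxy)‑4‑(TBS‑oxy)phenyl][(4S)‑2,2‑dimethyl‑1,3‑dioxolan‑4‑yl]methanol (syn)
Conditions: K‑Selectride, THF, –78 °C; buffered (pH 7) H2O2 work‑up
Reagents that add atoms: none
Why: Felkin–Anh 1,2‑induction: the bulky, non‑chelating hydride attacks anti to the α‑C–O bond to give the syn alcohol (expected dr ≥ 95:5, minor diastereomer removed by chromatography). This sets the benzylic centre with the spatial arrangement of the target's (R)‑carbinol; the descriptor reads S here only because the neighbours differ.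

**Step 7**
Reactants: **8** and **9**, trichloroethylene
Product: **10**, (S)‑{3,5‑bis(benzyloxy)‑4‑[(E)‑1,2‑dichlorovinyloxy]phenyl}[(4S)‑2,2‑dimethyl‑1,3‑dioxolan‑4‑yl]methanol
Conditions: CsF, K2CO3, DMF, 70 °C
Reagents that add atoms: none (the C2 unit comes from **9**)
Why: Fluoride unmasks the phenoxide, which adds to dichloroacetylene formed in situ (net vinylic substitution); carbonate does not ionise the secondary alcohol.

**Step 8**
Reactants: **10**
Product: **11**, (4S)‑4‑[(S)‑(benzyloxy){3,5‑bis(benzyloxy)‑4‑[(E)‑1,2‑dichlorovinyloxy]phenyl}methyl]‑2,2‑dimethyl‑1,3‑dioxolane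
Conditions: NaH, BnBr, cat. TBAI, THF–DMF, 0 °C→rt
Reagents that add atoms: benzyl bromide, BrCc1ccccc1
Why: Williamson etherification protects the carbinol from ketene trapping in step 12 and from iodination in step 14.

**Step 9**
Reactants: **11**
Product: **12**, (4S)‑4‑[(S)‑(benzyloxy)(3,5‑bis(benzyloxy)‑4‑ethynyloxyphenyl)methyl]‑2,2‑dimethyl‑1,3‑dioxolane
Conditions: n‑BuLi (2.2 equiv), THF, –78 °C; MeOH quench; used at once
Reagents that add atoms: none
Why: Dehydrochlorination to the chloroalkynyl ether and Cl–Li exchange give the lithium alkynyl ether, protonated to the aryl ethynyl ether; benzyl ethers and the acetonide are inert at –78 °C.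

**Step 10**
Reactants: **13**, 1,10‑dibromodecane (3 equiv) and **14**, allylmagnesium bromide
Product: **15**, 13‑bromotridec‑1‑ene
Conditions: Li2CuCl4 (2 mol %), THF, –10 °C→rt; distil
Reagents that add atoms: none
Why: Kochi Cu‑catalysed sp3–sp3 Grignard coupling; excess dibromide favours mono‑allylation.

**Step 11**
Reactants: **15** and **16**, 3‑ethoxycyclobut‑2‑en‑1‑one
Product: **17**, 3‑(tridec‑12‑en‑1‑yl)cyclobut‑2‑en‑1‑one
Conditions: Mg, THF; add to **16**, –78→0 °C; then 1 M HCl, rt
Reagents that add atoms: water, O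
Why: 1,2‑Grignard addition to the vinylogous ester, then acid hydrolysis and dehydration (Stork–Danheiser‑type transposition) gives the 3‑alkylcyclobutenone.

**Step 12 (key step)**
Reactants: **12** and **17** (1.5 equiv)
Product: **18**, 3‑{2,6‑bis(benzyloxy)‑4‑[(S)‑(benzyloxy)((4S)‑2,2‑dimethyl‑1,3‑dioxolan‑4‑yl)methyl]phenoxy}‑5‑(tridec‑12‑en‑1‑yl)phenol
Conditions: PhMe, 90 °C; then KOH, MeOH, rt
Reagents that add atoms: none
Why: Danheiser benzannulation. 4π opening of **17** gives a vinylketene, which undergoes regioselective [2+2] with the ynol ether (alkyne CH to the ketene carbonyl carbon). 4π opening and 6π electrocyclisation then give ring A as the 3‑aryloxy‑5‑alkylphenol. KOH cleaves any phenol ester formed with excess ketene.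

**Step 13**
Reactants: **18**
Product: **19**, (2S,3S)‑3‑(benzyloxy)‑3‑{3,5‑bis(benzyloxy)‑4‑[3‑hydroxy‑5‑(tridec‑12‑en‑1‑yl)phenoxy]phenyl}propane‑1,2‑diol
Conditions: AcOH–H2O (4:1), 45 °C
Reagents that add atoms: none
Why: Mild acetal hydrolysis frees the terminal diol without ionising the benzylic ether.

**Step 14**
Reactants: **19**
Product: **20**, 3‑{2,6‑bis(benzyloxy)‑4‑[(1R)‑1‑(benzyloxy)prop‑2‑en‑1‑yl]phenoxy}‑5‑(tridec‑12‑en‑1‑yl)phenol
Conditions: PPh3 (5 equiv), imidazole (5 equiv), I2 (3 equiv), PhMe, 90 °C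
Reagents that add atoms: none
Why: Garegg–Samuelsson deoxygenation converts the vicinal diol to the vinyl group, destroying the bought stereocentre after it has done its job. Excess PPh3 keeps free iodine away from the phenol ring.

**Step 15**
Reactants: **20**
Product: **21**, gravicycle tri‑O‑benzyl ether (both ring‑B phenols and the (R)‑carbinol benzylated, ring‑A OH free, saturated bridge)
Conditions: Grubbs II (10 mol %), PhMe (1 mM), 80 °C; then concentrate, H2 (50 bar), 70 °C, same pot
Reagents that add atoms: none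
Why: Ring‑closing metathesis closes the 22‑membered ring with loss of ethylene. The Ru residue, converted to a hydride under H2, then saturates the alkene without hydrogenolysing the allylic/benzylic C–O bond.

**Step 16**
Reactants: **21**
Product: **22**, gravicycle
Conditions: H2 (1 atm), 10 % Pd/C, EtOAc–EtOH, rt, stopped at 3 equiv uptake
Reagents that add atoms: none
Why: Hydrogenolysis cleaves the three PhCH2–O bonds; the secondary benzylic C–OH is much slower to cleave under neutral conditions.

## Compound list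

1 | 1,3‑bis(benzyloxy)benzene | C(Oc1cccc(OCc2ccccc2)c1)c1ccccc1 | starting material
2 | 2,6‑bis(benzyloxy)phenol | Oc1c(OCc2ccccc2)cccc1OCc1ccccc1 | intermediate
3 | 4‑bromo‑2,6‑bis(benzyloxy)phenol | Oc1c(OCc2ccccc2)cc(Br)cc1OCc1ccccc1 | intermediate
4 | TBS ether of 3 | CC(C)(C)[Si](C)(C)Oc1c(OCc2ccccc2)cc(Br)cc1OCc1ccccc1 | intermediate
5 | methyl (S)‑2,2‑dimethyl‑1,3‑dioxolane‑4‑carboxylate | COC(=O)[C@@H]1COC(C)(C)O1 | starting material (chiral pool)
6 | (S)‑Weinreb amide | CON(C)C(=O)[C@@H]1COC(C)(C)O1 | intermediate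
7 | aryl (4S)‑dioxolanyl ketone | CC(C)(C)[Si](C)(C)Oc1c(OCc2ccccc2)cc(cc1OCc1ccccc1)C(=O)[C@@H]1COC(C)(C)O1 | intermediate
8 | syn (S,4S) alcohol | CC(C)(C)[Si](C)(C)Oc1c(OCc2ccccc2)cc(cc1OCc1ccccc1)[C@H](O)[C@@H]1COC(C)(C)O1 | intermediate
9 | trichloroethylene | ClC=C(Cl)Cl | starting material
10 | (E)‑dichlorovinyl ether, free carbinol | Cl/C=C(/Cl)Oc1c(OCc2ccccc2)cc(cc1OCc1ccccc1)[C@H](O)[C@@H]1COC(C)(C)O1 | intermediate
11 | benzyl ether of 10 | Cl/C=C(/Cl)Oc1c(OCc2ccccc2)cc(cc1OCc1ccccc1)[C@H](OCc1ccccc1)[C@@H]1COC(C)(C)O1 | intermediate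
12 | aryl ethynyl ether | C#COc1c(OCc2ccccc2)cc(cc1OCc1ccccc1)[C@H](OCc1ccccc1)[C@@H]1COC(C)(C)O1 | intermediate
13 | 1,10‑dibromodecane | BrCCCCCCCCCCBr | starting material
14 | allylmagnesium bromide | C=CC[Mg]Br | starting material
15 | 13‑bromotridec‑1‑ene | C=CCCCCCCCCCCCBr | intermediate
16 | 3‑ethoxycyclobut‑2‑en‑1‑one | CCOC1=CC(=O)C1 | starting material
17 | 3‑(tridec‑12‑en‑1‑yl)cyclobut‑2‑en‑1‑one | C=CCCCCCCCCCCCC1=CC(=O)C1 | intermediate
18 | benzannulation product (acetonide) | Oc1cc(CCCCCCCCCCCC=C)cc(c1)Oc1c(OCc2ccccc2)cc(cc1OCc1ccccc1)[C@H](OCc1ccccc1)[C@@H]1COC(C)(C)O1 | intermediate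
19 | (2S,3S)‑diol | Oc1cc(CCCCCCCCCCCC=C)cc(c1)Oc1c(OCc2ccccc2)cc(cc1OCc1ccccc1)[C@H](OCc1ccccc1)[C@@H](O)CO | intermediate
20 | (R)‑vinyl carbinol benzyl ether (RCM diene) | Oc1cc(CCCCCCCCCCCC=C)cc(c1)Oc1c(OCc2ccccc2)cc(cc1OCc1ccccc1)[C@H](OCc1ccccc1)C=C | intermediate
21 | gravicycle tri‑O‑benzyl ether | Oc1cc2cc(c1)Oc1c(OCc3ccccc3)cc(cc1OCc1ccccc1)[C@H](OCc1ccccc1)CCCCCCCCCCCCC2 | intermediate
22 | gravicycle | Oc1cc2cc(c1)Oc1c(O)cc(cc1O)[C@H](O)CCCCCCCCCCCCC2 | target

## Summary

**Total steps:** 16 (step 15 is a one‑pot RCM/hydrogenation).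
**Longest linear sequence:** 13 (1 → 2 → 3 → 4 → 7 → 8 → 10 → 11 → 12 → 18 → 19 → 20 → 21 → 22).

**Steps most likely to fail, with fallbacks**

1. **Step 12 (benzannulation).** The aryloxyacetylene is less nucleophilic than alkoxyacetylenes and acid‑labile, so [2+2] with the vinylketene may be slow or low‑yielding. Fallback: buy ring A instead of building it. Couple the ring‑B phenol (desilylated, O‑benzylated analogue of **8**) with benzyl‑protected 3‑bromo‑5‑(tridec‑12‑enyl)phenol by Cu‑catalysed Ullmann etherification.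
2. **Step 15 (macro‑RCM).** The alkene next to the hindered allylic benzylic ether may give oligomers or isomerise. Fallback: cleave diol **19** with NaIO4 to the α‑benzyloxy aldehyde and close the ring by intramolecular Wittig olefination onto a chain‑terminal phosphonium salt (chain partner made from a ω‑bromoalkyl cyclobutenone), then hydrogenate.
3. **Step 16 (global hydrogenolysis).** The benzylic carbinol C–O could be over‑reduced. Fallback: change the protecting‑group plan. Carry the carbinol as a TBS ether (TBSOTf in step 8) so only phenolic benzyl ethers are hydrogenolysed, and release the alcohol last with fluoride.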